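**Strategy**

Everything rests on cutting the two C–C bonds at the enal: Cβ–CH2 (the eleven-methylene arm to piperidine ring A) and Cα–CH2 (the ten-methylene arm to ring B). The feature exploited is the trisubstituted unit CβH=Cα(CHO), whose three carbons are those of propynal diethyl acetal. In one operation the ring A alkylcopper adds syn across the alkyne and the resulting alkenylcopper is alkylated by the ring B iodide, which forms both bonds and sets the E geometry. The precursors are two N-Boc, O-TBS all-cis 6-alkyl-2-methylpiperidin-3-ols, one ending in a Grignard (ring A) and one in an iodide (ring B), both grown from one 6-allylpiperidine of aza-Achmatowicz origin.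

Key step: step 14

Remark: 4–8 are mixtures of C6 epimers that converge at iminium ion 9, and 12 and 15 are E/Z mixtures that converge on hydrogenation; the target is taken as the free base.

**Route**

Step 1
Reactants: 1 (S)-1-(furan-2-yl)ethanamine
Product: 2 tert-butyl N-[(1S)-1-(furan-2-yl)ethyl]carbamate
Conditions: Boc2O, Et3N, CH2Cl2, 0 °C → rt
Reagents that add atoms: di-tert-butyl dicarbonate, CC(C)(C)OC(=O)OC(=O)OC(C)(C)C
Why: Carbamate formation (N-acylation) at a primary amine, which leaves the stereocentre untouched.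

Step 2
Reactants: 2 tert-butyl N-[(1S)-1-(furan-2-yl)ethyl]carbamate
Product: 4 tert-butyl (2S)-6-hydroxy-2-methyl-3-oxo-3,6-dihydro-2H-pyridine-1-carboxylate (C6 epimers), via keto enal 3 (not isolated)
Conditions: mCPBA, CH2Cl2, 0 °C → rt
Reagents that add atoms: 3-chloroperoxybenzoic acid (mCPBA), OOC(=O)c1cccc(Cl)c1
Why: Aza-Achmatowicz rearrangement, in which furan epoxidation opens to the cis keto enal and the carbamate N–H closes onto the aldehyde; C2 keeps the configuration of 1.

Step 3
Reactants: 4 tert-butyl (2S)-6-hydroxy-2-methyl-3-oxo-3,6-dihydro-2H-pyridine-1-carboxylate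
Product: 5 tert-butyl (2S)-6-methoxy-2-methyl-3-oxo-3,6-dihydro-2H-pyridine-1-carboxylate (C6 epimers)
Conditions: CH(OMe)3, BF3·OEt2 (cat.), 4 Å MS, CH2Cl2, 0 °C
Reagents that add atoms: trimethyl orthoformate, COC(OC)OC
Why: Acid-catalysed N,O-acetal formation through the N-acyliminium ion, which locks the ring form so that the ketone can be handled separately.

Step 4
Reactants: 5 tert-butyl (2S)-6-methoxy-2-methyl-3-oxo-3,6-dihydro-2H-pyridine-1-carboxylate
Product: 6 tert-butyl (2S)-6-methoxy-2-methyl-3-oxopiperidine-1-carboxylate (C6 epimers)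
Conditions: H2 (1 atm), Pd/C, EtOAc, rt
Reagents that add atoms: none
Why: Heterogeneous hydrogenation of the enone C=C under neutral conditions, which should spare the ketone, the carbamate and the N,O-acetal.

Step 5
Reactants: 6 tert-butyl (2S)-6-methoxy-2-methyl-3-oxopiperidine-1-carboxylate
Product: 7 tert-butyl (2S,3S)-3-hydroxy-6-methoxy-2-methylpiperidine-1-carboxylate (C6 epimers)
Conditions: LiBH(s-Bu)3, THF, −78 °C; then H2O
Reagents that add atoms: none
Why: Hydride reduction of a ketone; A(1,3) strain to the Boc group holds the 2-methyl axial, so the bulky borohydride should attack C3 from the opposite face and place the new OH cis to methyl (3S).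

Step 6
Reactants: 7 tert-butyl (2S,3S)-3-hydroxy-6-methoxy-2-methylpiperidine-1-carboxylate
Product: 8 tert-butyl (2S,3S)-3-[(tert-butyldimethylsilyl)oxy]-6-methoxy-2-methylpiperidine-1-carboxylate (C6 epimers)
Conditions: TBSCl, imidazole, DMAP (cat.), DMF, 40 °C
Reagents that add atoms: tert-butyldimethylsilyl chloride, CC(C)(C)[Si](C)(C)Cl
Why: O-Silylation of a secondary alcohol under basic conditions without a Lewis acid, so the N,O-acetal should stay intact.

Step 7
Reactants: 8 tert-butyl (2S,3S)-3-[(tert-butyldimethylsilyl)oxy]-6-methoxy-2-methylpiperidine-1-carboxylate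
Product: 10 tert-butyl (2S,3S,6S)-3-[(tert-butyldimethylsilyl)oxy]-2-methyl-6-(prop-2-en-1-yl)piperidine-1-carboxylate, via N-acyliminium ion 9 (not isolated)
Conditions: allylSiMe3, BF3·OEt2, CH2Cl2, −78 °C
Reagents that add atoms: allyltrimethylsilane, C=CC[Si](C)(C)C
Why: Hosomi–Sakurai allylation of an N-acyliminium ion; with the 2-methyl held axial by A(1,3) strain, axial attack through a chair-like transition state should deliver allyl to the same face and give the 2,6-cis, all-cis ring (6S because allyl outranks C5).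

Step 8
Reactants: 10 tert-butyl (2S,3S,6S)-3-[(tert-butyldimethylsilyl)oxy]-2-methyl-6-(prop-2-en-1-yl)piperidine-1-carboxylate; 11 10-bromodec-1-ene
Product: 12 tert-butyl (2S,3S,6S)-6-(11-bromoundec-2-en-1-yl)-3-[(tert-butyldimethylsilyl)oxy]-2-methylpiperidine-1-carboxylate (E/Z mixture)
Conditions: second-generation Grubbs catalyst, RuCl2(=CHPh)(PCy3)(SIMes) (5 mol %), 1,4-benzoquinone (10 mol %), 11 (4 equiv), CH2Cl2, 40 °C
Reagents that add atoms: none
Why: Olefin cross-metathesis of two terminal alkenes, driven by loss of ethylene and by excess of the cheap partner, with benzoquinone added to suppress double-bond migration that would change the chain length.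

Step 9
Reactants: 12 tert-butyl (2S,3S,6S)-6-(11-bromoundec-2-en-1-yl)-3-[(tert-butyldimethylsilyl)oxy]-2-methylpiperidine-1-carboxylate
Product: 13 tert-butyl (2S,3S,6R)-6-(11-bromoundecyl)-3-[(tert-butyldimethylsilyl)oxy]-2-methylpiperidine-1-carboxylate
Conditions: H2 (1 atm), Pd/C, EtOAc, rt
Reagents that add atoms: none
Why: Heterogeneous hydrogenation of a disubstituted alkene under neutral conditions, which should leave the primary bromide, carbamate and silyl ether alone (the C6 descriptor changes to R without any change in space).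

Step 10
Reactants: 10 tert-butyl (2S,3S,6S)-3-[(tert-butyldimethylsilyl)oxy]-2-methyl-6-(prop-2-en-1-yl)piperidine-1-carboxylate; 14 9-bromonon-1-ene
Product: 15 tert-butyl (2S,3S,6S)-6-(10-bromodec-2-en-1-yl)-3-[(tert-butyldimethylsilyl)oxy]-2-methylpiperidine-1-carboxylate (E/Z mixture)
Conditions: second-generation Grubbs catalyst, RuCl2(=CHPh)(PCy3)(SIMes) (5 mol %), 1,4-benzoquinone (10 mol %), 14 (4 equiv), CH2Cl2, 40 °C
Reagents that add atoms: none
Why: Olefin cross-metathesis as in step 8, here with the nine-carbon bromoalkene to build the ten-carbon arm.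

Step 11
Reactants: 15 tert-butyl (2S,3S,6S)-6-(10-bromodec-2-en-1-yl)-3-[(tert-butyldimethylsilyl)oxy]-2-methylpiperidine-1-carboxylate
Product: 16 tert-butyl (2S,3S,6R)-6-(10-bromodecyl)-3-[(tert-butyldimethylsilyl)oxy]-2-methylpiperidine-1-carboxylate
Conditions: H2 (1 atm), Pd/C, EtOAc, rt
Reagents that add atoms: none
Why: Heterogeneous alkene hydrogenation as in step 9.

Step 12
Reactants: 16 tert-butyl (2S,3S,6R)-6-(10-bromodecyl)-3-[(tert-butyldimethylsilyl)oxy]-2-methylpiperidine-1-carboxylate
Product: 17 tert-butyl (2S,3S,6R)-3-[(tert-butyldimethylsilyl)oxy]-6-(10-iododecyl)-2-methylpiperidine-1-carboxylate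
Conditions: NaI, acetone, reflux
Reagents that add atoms: sodium iodide, [Na+].[I-]
Why: Finkelstein halide exchange (SN2) at a primary carbon, driven by precipitation of NaBr; no stereocentre is involved.

Step 13
Reactants: 13 tert-butyl (2S,3S,6R)-6-(11-bromoundecyl)-3-[(tert-butyldimethylsilyl)oxy]-2-methylpiperidine-1-carboxylate
Product: 18 {11-[(2R,5S,6S)-1-(tert-butoxycarbonyl)-5-[(tert-butyldimethylsilyl)oxy]-6-methylpiperidin-2-yl]undecyl}magnesium bromide (titrated Et2O solution, used at once)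
Conditions: Mg turnings (I2-activated), Et2O, 35 °C
Reagents that add atoms: magnesium, [Mg]
Why: Grignard formation by insertion of magnesium into a primary C–Br bond; the hindered tert-butyl carbamate and the silyl ether should not be attacked by a primary alkylmagnesium halide at this temperature.

Step 14
Reactants: 18 ring A undecylmagnesium bromide; 19 3,3-diethoxyprop-1-yne; 17 ring B decyl iodide
Product: 22 N,N′-di-Boc-O,O′-di-TBS diethyl acetal of enal 24 (E alkene), via ring A alkylcopper 20 (not isolated), via Z-alkenylcopper 21 (not isolated)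
Conditions: CuBr·SMe2 (1.0 equiv), Et2O/Me2S, −45 °C; 19, −45 → −30 °C; then P(OEt)3, DMPU, 17 (1.5 equiv), −45 → −10 °C; aq NH4Cl/NH3
Reagents that add atoms: none
Why: Transmetalation of 18 to CuBr gives the alkylcopper–MgBr2 reagent 20, which adds syn across the terminal alkyne of 19; coordination of the metals to an acetal oxygen should place copper on the carbon next to the acetal and the undecyl arm on the terminal CH, giving the Z-alkenylcopper 21. Alkylation of 21 by the primary iodide 17 (oxidative addition at copper and reductive elimination, accelerated by the phosphite and the polar cosolvent) proceeds with retention, so the decyl arm ends cis to the undecyl arm and the acetal trans to it, which is the E geometry of the target. The closest known reaction type is the carbocupration of propargylic acetals and ketals followed by trapping of the alkenylcopper with electrophiles such as methyl iodide, allyl bromide or iodine; a long unactivated iodide is a slower partner than these, and this is where the route carries its risk. No ring is closed and no stereocentre is created; the only new stereochemical element is the alkene geometry, set by syn addition and retentive substitution. The step needs regioselectivity (from the chelating acetal), the right arm on the right carbon (from the order of addition) and chemoselectivity against β-elimination of ethoxide to the allenyl ether (21 is kept at or below −30 °C until iodide, phosphite and DMPU are present); carbamates and silyl ethers are inert to organocopper reagents.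

Step 15
Reactants: 22 N,N′-di-Boc-O,O′-di-TBS diethyl acetal of enal 24
Product: 24 (2E)-14-[(2R,5S,6S)-5-hydroxy-6-methylpiperidin-2-yl]-2-{10-[(2R,5S,6S)-5-hydroxy-6-methylpiperidin-2-yl]decyl}tetradec-2-enal, via dihydrochloride 23 (not isolated)
Conditions: 3 M HCl (aq)/THF (1:2), rt → 40 °C; then NaHCO3 (aq), 0 °C, CHCl3 extraction
Reagents that add atoms: water, O
Why: Acid hydrolysis of the acetal, acidolysis of both Boc groups and protodesilylation of both TBS ethers in one pot; the E enal is also the more stable isomer, and the amines stay protonated (23) until the cold neutralisation, so they should not add to the enal.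

**Compound list**

1 | (S)-1-(furan-2-yl)ethanamine | C[C@H](N)c1ccco1 | starting material
2 | tert-butyl N-[(1S)-1-(furan-2-yl)ethyl]carbamate | C[C@H](NC(=O)OC(C)(C)C)c1ccco1 | intermediate
3 | tert-butyl N-[(2S,4Z)-3,6-dioxohex-4-en-2-yl]carbamate (ring-opened keto enal) | C[C@H](NC(=O)OC(C)(C)C)C(=O)/C=C\C=O | intermediate (not isolated)
4 | tert-butyl (2S)-6-hydroxy-2-methyl-3-oxo-3,6-dihydro-2H-pyridine-1-carboxylate (C6 epimers) | C[C@@H]1N(C(=O)OC(C)(C)C)C(O)C=CC1=O | intermediate
5 | tert-butyl (2S)-6-methoxy-2-methyl-3-oxo-3,6-dihydro-2H-pyridine-1-carboxylate (C6 epimers) | C[C@@H]1N(C(=O)OC(C)(C)C)C(OC)C=CC1=O | intermediate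
6 | tert-butyl (2S)-6-methoxy-2-methyl-3-oxopiperidine-1-carboxylate (C6 epimers) | C[C@@H]1N(C(=O)OC(C)(C)C)C(OC)CCC1=O | intermediate
7 | tert-butyl (2S,3S)-3-hydroxy-6-methoxy-2-methylpiperidine-1-carboxylate (C6 epimers) | C[C@@H]1N(C(=O)OC(C)(C)C)C(OC)CC[C@@H]1O | intermediate
8 | tert-butyl (2S,3S)-3-[(tert-butyldimethylsilyl)oxy]-6-methoxy-2-methylpiperidine-1-carboxylate (C6 epimers) | C[C@@H]1N(C(=O)OC(C)(C)C)C(OC)CC[C@@H]1O[Si](C)(C)C(C)(C)C | intermediate
9 | (2S,3S)-1-(tert-butoxycarbonyl)-3-[(tert-butyldimethylsilyl)oxy]-2-methyl-2,3,4,5-tetrahydropyridin-1-ium (N-acyliminium ion) | C[C@@H]1[N+](C(=O)OC(C)(C)C)=CCC[C@@H]1O[Si](C)(C)C(C)(C)C | intermediate (not isolated)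
10 | tert-butyl (2S,3S,6S)-3-[(tert-butyldimethylsilyl)oxy]-2-methyl-6-(prop-2-en-1-yl)piperidine-1-carboxylate (all-cis) | C[C@@H]1N(C(=O)OC(C)(C)C)[C@H](CC=C)CC[C@@H]1O[Si](C)(C)C(C)(C)C | intermediate
11 | 10-bromodec-1-ene | C=CCCCCCCCCBr | starting material
12 | tert-butyl (2S,3S,6S)-6-(11-bromoundec-2-en-1-yl)-3-[(tert-butyldimethylsilyl)oxy]-2-methylpiperidine-1-carboxylate (E/Z mixture) | C[C@@H]1N(C(=O)OC(C)(C)C)[C@H](CC=CCCCCCCCCBr)CC[C@@H]1O[Si](C)(C)C(C)(C)C | intermediate
13 | tert-butyl (2S,3S,6R)-6-(11-bromoundecyl)-3-[(tert-butyldimethylsilyl)oxy]-2-methylpiperidine-1-carboxylate (ring A bromide) | C[C@@H]1N(C(=O)OC(C)(C)C)[C@H](CCCCCCCCCCCBr)CC[C@@H]1O[Si](C)(C)C(C)(C)C | intermediate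
14 | 9-bromonon-1-ene | C=CCCCCCCCBr | starting material
15 | tert-butyl (2S,3S,6S)-6-(10-bromodec-2-en-1-yl)-3-[(tert-butyldimethylsilyl)oxy]-2-methylpiperidine-1-carboxylate (E/Z mixture) | C[C@@H]1N(C(=O)OC(C)(C)C)[C@H](CC=CCCCCCCCBr)CC[C@@H]1O[Si](C)(C)C(C)(C)C | intermediate
16 | tert-butyl (2S,3S,6R)-6-(10-bromodecyl)-3-[(tert-butyldimethylsilyl)oxy]-2-methylpiperidine-1-carboxylate (ring B bromide) | C[C@@H]1N(C(=O)OC(C)(C)C)[C@H](CCCCCCCCCCBr)CC[C@@H]1O[Si](C)(C)C(C)(C)C | intermediate
17 | tert-butyl (2S,3S,6R)-3-[(tert-butyldimethylsilyl)oxy]-6-(10-iododecyl)-2-methylpiperidine-1-carboxylate (ring B decyl iodide) | ICCCCCCCCCC[C@@H]1CC[C@H](O[Si](C)(C)C(C)(C)C)[C@H](C)N1C(=O)OC(C)(C)C | intermediate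
18 | {11-[(2R,5S,6S)-1-(tert-butoxycarbonyl)-5-[(tert-butyldimethylsilyl)oxy]-6-methylpiperidin-2-yl]undecyl}magnesium bromide (ring A Grignard) | C[C@@H]1N(C(=O)OC(C)(C)C)[C@H](CCCCCCCCCCC[Mg]Br)CC[C@@H]1O[Si](C)(C)C(C)(C)C | intermediate
19 | 3,3-diethoxyprop-1-yne | C#CC(OCC)OCC | starting material
20 | ring A undecylcopper–MgBr2 reagent | C[C@@H]1N(C(=O)OC(C)(C)C)[C@H](CCCCCCCCCCC[Cu])CC[C@@H]1O[Si](C)(C)C(C)(C)C.Br[Mg]Br | intermediate (not isolated)
21 | (Z)-alkenylcopper–MgBr2 reagent: copper on the carbon next to the acetal, cis to the ring A undecyl arm | C[C@@H]1N(C(=O)OC(C)(C)C)[C@H](CCCCCCCCCCC/C=C(/C(OCC)OCC)[Cu])CC[C@@H]1O[Si](C)(C)C(C)(C)C.Br[Mg]Br | intermediate (not isolated)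
22 | N,N′-di-Boc-O,O′-di-TBS derivative of 24 with the aldehyde as diethyl acetal (E alkene, ring centres as in 24) | C[C@@H]1N(C(=O)OC(C)(C)C)[C@H](CCCCCCCCCCC/C=C(/C(OCC)OCC)CCCCCCCCCC[C@@H]2CC[C@H](O[Si](C)(C)C(C)(C)C)[C@H](C)N2C(=O)OC(C)(C)C)CC[C@@H]1O[Si](C)(C)C(C)(C)C | intermediate
23 | dihydrochloride of 24 | C[C@@H]1N[C@H](CCCCCCCCCCC/C=C(/C=O)CCCCCCCCCC[C@@H]2CC[C@H](O)[C@H](C)N2)CC[C@@H]1O.Cl.Cl | intermediate (not isolated)
24 | (2E)-14-[(2R,5S,6S)-5-hydroxy-6-methylpiperidin-2-yl]-2-{10-[(2R,5S,6S)-5-hydroxy-6-methylpiperidin-2-yl]decyl}tetradec-2-enal (CNP0177491.1) | C[C@@H]1N[C@H](CCCCCCCCCCC/C=C(/C=O)CCCCCCCCCC[C@@H]2CC[C@H](O)[C@H](C)N2)CC[C@@H]1O | target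

**Step count and risks**

Total step count: 15. Longest linear sequence: 12 steps (steps 1–7, 8, 9, 13, 14, 15; the ring B branch through steps 10, 11, 12 is equally long).

Steps most likely to fail:

1. Step 14. The alkenylcopper may lose ethoxide (β-elimination to the allenyl ether) faster than the unactivated iodide alkylates it, or the alkylation may stall at the temperature the reagent tolerates. The fallback sets out from 21 (made from 18 and 19 exactly as in step 14) and from 17, and returns at 22. Alkenylcopper 21 is quenched at −45 °C with I2, a fast trapping, to give tert-butyl (2S,3S,6R)-3-[(tert-butyldimethylsilyl)oxy]-6-[(12Z)-14,14-diethoxy-13-iodotetradec-12-en-1-yl]-2-methylpiperidine-1-carboxylate F1. Iodide 17 is converted with Zn dust and LiCl (THF, 40 °C) into the ring B decylzinc iodide F2. Negishi coupling of the two (PdCl2(dppf), THF/DMA, rt → 50 °C) should attach the second arm with retention of geometry and give 22.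

2. Step 7. The silane may add to the wrong face of iminium ion 9 (2,6-trans epimer), or the ion may collapse to the enecarbamate. The fallback sets out from 2 and returns at 13 and 16; it puts the chain on the furan before the ring is made and sets C6 by hydride instead of carbon.
   - Twofold lithiation of 2 (n-BuLi, 2.2 equiv, THF, −78 → −20 °C; N–H and furan C5–H) and alkylation with excess 1,11-dibromoundecane should give the 5-(11-bromoundecyl)furan carbamate F3; 1,10-dibromodecane gives the decyl analogue F4.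
   - mCPBA oxidation (aza-Achmatowicz) gives the 6-alkyl-6-hydroxy dihydropyridinones F5 and F6.
   - Et3SiH/BF3·OEt2 (CH2Cl2, −78 °C) reduces the tertiary N-acyliminium ions. The enone ring is nearly flat, so the silane should approach anti to the pseudoaxial 2-methyl and leave the chain cis to methyl in the enone F7 and its decyl analogue F8.
   - H2 over Pd/C gives the ketone F9 and its decyl analogue F10; LiBH(s-Bu)3 gives the cis alcohol F11 and its decyl analogue F12; TBSOTf/2,6-lutidine (−78 °C) gives 13 and 16.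

3. Step 8 (and its twin, step 10). Self-metathesis of 10 and ruthenium hydride-induced double-bond migration before metathesis would give dimers and chain-shortened homologues, the latter hard to remove from a target whose two arms differ by one CH2. The fallback sets out from 10 and returns at 13 and 16, so steps 9 and 11 are no longer needed. Hydroboration of 10 with 9-BBN (THF, rt) gives the B-alkyl-9-borabicyclo[3.3.1]nonane F13. This is coupled in the same flask with excess 1,8-dibromooctane (Pd(OAc)2, PCy3, K3PO4·H2O, THF, rt; alkyl–alkyl Suzuki–Miyaura coupling) to give 13; with 1,7-dibromoheptane it gives 16.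

**Further compounds**

F1 | step 14 | tert-butyl (2S,3S,6R)-3-[(tert-butyldimethylsilyl)oxy]-6-[(12Z)-14,14-diethoxy-13-iodotetradec-12-en-1-yl]-2-methylpiperidine-1-carboxylate | C[C@@H]1N(C(=O)OC(C)(C)C)[C@H](CCCCCCCCCCC/C=C(/C(OCC)OCC)I)CC[C@@H]1O[Si](C)(C)C(C)(C)C
F2 | step 14 | {10-[(2R,5S,6S)-1-(tert-butoxycarbonyl)-5-[(tert-butyldimethylsilyl)oxy]-6-methylpiperidin-2-yl]decyl}zinc iodide | I[Zn]CCCCCCCCCC[C@@H]1CC[C@H](O[Si](C)(C)C(C)(C)C)[C@H](C)N1C(=O)OC(C)(C)C
F3 | step 7 | tert-butyl N-[(1S)-1-[5-(11-bromoundecyl)furan-2-yl]ethyl]carbamate | C[C@H](NC(=O)OC(C)(C)C)c1ccc(CCCCCCCCCCCBr)o1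
F4 | step 7 | tert-butyl N-[(1S)-1-[5-(10-bromodecyl)furan-2-yl]ethyl]carbamate | C[C@H](NC(=O)OC(C)(C)C)c1ccc(CCCCCCCCCCBr)o1
F5 | step 7 | tert-butyl (2S)-6-(11-bromoundecyl)-6-hydroxy-2-methyl-3-oxo-3,6-dihydro-2H-pyridine-1-carboxylate (C6 epimers) | C[C@@H]1N(C(=O)OC(C)(C)C)C(O)(CCCCCCCCCCCBr)C=CC1=O
F6 | step 7 | tert-butyl (2S)-6-(10-bromodecyl)-6-hydroxy-2-methyl-3-oxo-3,6-dihydro-2H-pyridine-1-carboxylate (C6 epimers) | C[C@@H]1N(C(=O)OC(C)(C)C)C(O)(CCCCCCCCCCBr)C=CC1=O
F7 | step 7 | tert-butyl (2S,6R)-6-(11-bromoundecyl)-2-methyl-3-oxo-3,6-dihydro-2H-pyridine-1-carboxylate | C[C@@H]1N(C(=O)OC(C)(C)C)[C@H](CCCCCCCCCCCBr)C=CC1=O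
F8 | step 7 | tert-butyl (2S,6R)-6-(10-bromodecyl)-2-methyl-3-oxo-3,6-dihydro-2H-pyridine-1-carboxylate | C[C@@H]1N(C(=O)OC(C)(C)C)[C@H](CCCCCCCCCCBr)C=CC1=O
F9 | step 7 | tert-butyl (2S,6R)-6-(11-bromoundecyl)-2-methyl-3-oxopiperidine-1-carboxylate | C[C@@H]1N(C(=O)OC(C)(C)C)[C@H](CCCCCCCCCCCBr)CCC1=O
F10 | step 7 | tert-butyl (2S,6R)-6-(10-bromodecyl)-2-methyl-3-oxopiperidine-1-carboxylate | C[C@@H]1N(C(=O)OC(C)(C)C)[C@H](CCCCCCCCCCBr)CCC1=O
F11 | step 7 | tert-butyl (2S,3S,6R)-6-(11-bromoundecyl)-3-hydroxy-2-methylpiperidine-1-carboxylate | C[C@@H]1N(C(=O)OC(C)(C)C)[C@H](CCCCCCCCCCCBr)CC[C@@H]1O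
F12 | step 7 | tert-butyl (2S,3S,6R)-6-(10-bromodecyl)-3-hydroxy-2-methylpiperidine-1-carboxylate | C[C@@H]1N(C(=O)OC(C)(C)C)[C@H](CCCCCCCCCCBr)CC[C@@H]1O
F13 | step 8 | tert-butyl (2S,3S,6R)-6-[3-(9-borabicyclo[3.3.1]nonan-9-yl)propyl]-3-[(tert-butyldimethylsilyl)oxy]-2-methylpiperidine-1-carboxylate | C[C@@H]1N(C(=O)OC(C)(C)C)[C@H](CCCB2C3CCCC2CCC3)CC[C@@H]1O[Si](C)(C)C(C)(C)C
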